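**Retrosynthetic overview**

1. Numbering used throughout: C-1 = quaternary ring-fusion carbon (CH3), C-2/C-3 = ring A CH2, C-4 = isopropyl carbinol, C-5 = ring-fusion CH, C-6 = acyloxy CH, C-7 = CH2, C-8 = methyl carbinol, C-9=C-10 = alkene (C-10 on C-1); β = face of the C-1 methyl. Late disconnections: phenol silyl ether, iPr–C-4 (organocerium addition to a ring A ketone), C-6–H (chelation-controlled reduction), C-6 ester.
2. Seven-membered ring B ⇐ Grob fragmentation of the cyclobutane bond C-6–C-10 (a bond absent from the target) in a cyclobutane-fused cyclopentane whose C-9 mesylate can lie anti to that bond. This gives the C-6 ketone and C-9=C-10 at once; the 8α-carbinol is set beforehand by enolate methylation and hydroxylation at C-8, and C-5 then epimerises to the trans ring fusion.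
3. Cyclobutane ⇐ intramolecular enone–alkene [2+2] photocycloaddition of a 3-silyloxycyclopentenone (from cyclopentane-1,3-dione) onto (R)-3-methylcyclopent-2-en-1-ol, the two held by a temporary O–Si(iPr)2–O tether. It forms C-1–C-10 and C-5–C-6 and the quaternary centre C-1.
4. Enabling feature: the oxygens on C-4 (ring A) and C-6 (ring B) are 1,3-related through C-5, so one silicon atom bridges them in a six-membered ring. In addition the C-6 oxygen and C-9 are 1,3-related through C-10, so ring B is the perimeter of a bicyclo[3.2.0]heptane whose central bond can be fragmented.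
5. Ring order: ring A (purchased) → cyclobutane and silicon ring (key step) → ring B by fragmentation. The C-4 carbinol centre relays chirality to C-1 and is then oxidised and rebuilt.

Key step: step 3

Remark: 4-[(tert-butyldimethylsilyl)oxy]benzoic acid is taken as a purchasable reagent; C-numbers and α/β refer to the numbering above, for intermediates as well; ring C is the five-membered ring C-6 to C-10 of the photoadduct, and its concave face is the one that looks at C-1.

**Route**

Step 1
Reactants: 1 3-methylcyclopent-2-en-1-one
Product: 2 (R)-3-methylcyclopent-2-en-1-ol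
Conditions: (S)-2-methyl-CBS-oxazaborolidine (0.1 equiv), BH3·SMe2, THF, −20 °C
Reagents that add atoms: none
Why: CBS reduction: with the alkenyl carbon as the large group the (S)-catalyst should deliver hydride 1,2 to the face that gives the (R)-carbinol, whose centre (C-4) later steers the photocycloaddition through the tether and is oxidised away in step 14.

Step 2
Reactants: 2 (R)-3-methylcyclopent-2-en-1-ol; 3 cyclopentane-1,3-dione
Product: 5 3-({diisopropyl[(1R)-3-methylcyclopent-2-en-1-yloxy]silyl}oxy)cyclopent-2-en-1-one, via chlorosilane 4 (not isolated)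
Conditions: iPr2SiCl2, Et3N, DMAP (0.05 equiv), CH2Cl2, −20 → 0 °C; then 3, Et3N, 0 °C → rt
Reagents that add atoms: dichlorodiisopropylsilane, CC(C)[Si](Cl)(Cl)C(C)C
Why: Sequential silyl ether formation: the hindered dichlorosilane should take up one secondary alkoxide at low temperature, and the enol of the 1,3-dione is then O-silylated to the vinylogous silyl ester that serves as temporary tether; the carbinol centre is not touched.

Step 3
Reactants: 5 3-({diisopropyl[(1R)-3-methylcyclopent-2-en-1-yloxy]silyl}oxy)cyclopent-2-en-1-one
Product: 6 silicon-bridged cis-anti-cis cyclobutane photoadduct (C-9 ketone)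
Conditions: hν (300–350 nm, Pyrex), degassed MeCN (0.01 M), 0 °C
Reagents that add atoms: none
Why: Excitation of the 3-silyloxy enone (the chromophore of a de Mayo substrate) gives its triplet, whose β-carbon C-6 should add to the unsubstituted alkene carbon C-5 to leave a tertiary radical at C-1 that collapses onto C-10; this is an intramolecular enone–alkene [2+2] photocycloaddition through a temporary silicon tether, closest to known silicon- and acetal-tethered enone–olefin photocycloadditions and to de Mayo reactions of enol derivatives of cyclopentane-1,3-dione. The six-membered 1,3-dioxa-2-silacyclohexane closes with the first bond in the straight 1,6 mode (the crossed mode would need a seven-membered ring and a secondary radical), and the cyclobutane closes by radical recombination, necessarily cis on both five-membered rings. The quaternary centre C-1 and C-5 are set by the C-4 carbinol centre, because the tether can deliver the enone only to the face of ring A that carries O-4; C-6 and C-10 follow from the ring fusions (cis-anti-cis, since O-6 must be cis to C-4 on the cyclobutane) and are erased later. The step needs regioselectivity (C-6 to C-5, C-10 to C-1), which an untethered reaction would not be expected to control, and facial selectivity; both are secured by the O–Si–O bridge between the C-4 and C-6 oxygens.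

Step 4
Reactants: 6 silicon-bridged cis-anti-cis cyclobutane photoadduct (C-9 ketone)
Product: 7 8-methyl ketone
Conditions: LiN(iPr)2, THF, −78 °C; then MeI, −78 → −40 °C
Reagents that add atoms: iodomethane, CI
Why: Enolate C-alkylation: the C-9 ketone can enolise only towards C-8, since the other α-carbon C-10 is the cyclobutane ring-fusion carbon, and MeI should enter from the convex face; the configuration of the new centre is immaterial because C-8 is enolised again in step 5.

Step 5
Reactants: 7 8-methyl ketone
Product: 8 8-hydroxy-8-methyl ketone (hydroxyl on the convex face)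
Conditions: KN(SiMe3)2, THF, −78 °C; then 2-(phenylsulfonyl)-3-phenyloxaziridine, −78 °C; AcOH quench
Reagents that add atoms: 2-(phenylsulfonyl)-3-phenyloxaziridine, O=S(=O)(c1ccccc1)N1OC1c1ccccc1
Why: Davis enolate hydroxylation: the enolate can again form only towards C-8, and the oxaziridine should approach its convex face because the concave face is covered by the cyclobutane and the C-1 methyl group, which places the oxygen convex and the methyl concave at C-8, the arrangement that becomes 8α-OH, 8β-methyl in the target.

Step 6
Reactants: 8 8-hydroxy-8-methyl ketone (hydroxyl on the convex face)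
Product: 9 8-O-triethylsilyl ether
Conditions: Et3SiOTf, 2,6-lutidine, CH2Cl2, −78 → 0 °C
Reagents that add atoms: triethylsilyl trifluoromethanesulfonate, CC[Si](CC)(CC)OS(=O)(=O)C(F)(F)F
Why: Silyl ether formation with the silyl triflate, which is reactive enough for the tertiary α-hydroxyl; the group keeps O-8 from displacing the C-9 leaving group in step 9, and no stereocentre is changed.

Step 7
Reactants: 9 8-O-triethylsilyl ether
Product: 10 C-9 alcohol (hydroxyl on the concave face)
Conditions: NaBH4, THF/EtOH (4:1), −20 → 0 °C
Reagents that add atoms: none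
Why: Hydride reduction of the ketone: the concave face of C-9 is blocked by the cyclobutane and by the C-1 methyl group, which sits cis to C-9 on the four-membered ring, so NaBH4 should attack from the convex face and place the new hydroxyl on the concave face, trans to H-10 and to the C-8 oxygen, as the fragmentation requires.

Step 8
Reactants: 10 C-9 alcohol (hydroxyl on the concave face)
Product: 11 C-9 methanesulfonate
Conditions: MsCl, Et3N, CH2Cl2, −10 → 0 °C
Reagents that add atoms: methanesulfonyl chloride, CS(=O)(=O)Cl
Why: Sulfonate ester formation through the sulfene, which reaches even a hindered secondary hydroxyl; the C–O bond is not broken, so the configuration at C-9 is retained, and the two silyl groups are inert to MsCl/Et3N.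

Step 9
Reactants: 11 C-9 methanesulfonate
Product: 14 trans-fused 4α,8α-dihydroxy-6-ketone (5α-H), via cis-fused silyl ether ketone 12 (not isolated), via trans-fused silyl ether ketone 13 (not isolated)
Conditions: Bu4NF (2.5 equiv), THF, −20 → 0 °C; then K2CO3, MeOH, 0 °C → rt; then AcOH (excess), Bu4NF, rt
Reagents that add atoms: none
Why: Grob (Wharton-type) fragmentation of a 1,3-diol monosulfonate: fluoride should cleave the dialkoxysilane faster than the tertiary triethylsilyl ether, and the C-6 cyclobutanolate then pushes the strained C-6–C-10 bond into the C-9=C-10 double bond while the concave mesylate, which an envelope of ring C can place antiperiplanar to that bond with H-9 and H-10 cis, departs to give the C-6 ketone and the cis alkene; K2CO3/MeOH should then epimerise C-5 (α to the new ketone) to the trans ring fusion, which relieves the all-cis arrangement of C-10, C-6 and O-4 on ring A, while O-8 is still silylated and cannot undergo retro-aldol cleavage, and buffered fluoride finally frees the 8α-hydroxyl.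

Step 10
Reactants: 14 trans-fused 4α,8α-dihydroxy-6-ketone (5α-H)
Product: 15 4α-triethylsilyl ether
Conditions: Et3SiCl, imidazole, CH2Cl2, 0 °C
Reagents that add atoms: chlorotriethylsilane, CC[Si](Cl)(CC)CC
Why: Silyl ether formation at the only secondary hydroxyl (the tertiary allylic 8-OH is too hindered for Et3SiCl/imidazole), which masks O-4 so that only the 8α-hydroxyl can direct the reduction; no stereocentre is changed.

Step 11
Reactants: 15 4α-triethylsilyl ether
Product: 16 6α,8α-diol
Conditions: Et2BOMe, THF/MeOH (4:1), −78 °C; then NaBH4, −78 °C; AcOH quench, MeOH co-evaporation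
Reagents that add atoms: none
Why: Narasaka–Prasad reduction: Et2BOMe should tie the 8α-hydroxyl and the C-6 carbonyl oxygen into a six-membered boron chelate on the α-face, so that NaBH4 attacks C-6 from the β-face and gives the 6α-alcohol (syn-1,3-diol with the 8α-OH).

Step 12
Reactants: 16 6α,8α-diol; 17 4-[(tert-butyldimethylsilyl)oxy]benzoic acid
Product: 18 6α-aryl ester (4α-OSiEt3)
Conditions: EDC·HCl, DMAP, CH2Cl2, rt
Reagents that add atoms: none
Why: Steglich esterification of the only secondary hydroxyl (the tertiary 8-OH does not compete) with the silyl-protected acid; the C-6 configuration is retained because the C–O bond is not broken.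

Step 13
Reactants: 18 6α-aryl ester (4α-OSiEt3)
Product: 19 4α-alcohol
Conditions: PPTS (0.2 equiv), MeOH/CH2Cl2, 0 °C
Reagents that add atoms: none
Why: Acid-catalysed methanolysis of the secondary triethylsilyl ether, under which the aryl tert-butyldimethylsilyl ether, the benzoate and the tertiary alcohol should survive.

Step 14
Reactants: 19 4α-alcohol
Product: 20 C-4 ketone
Conditions: Dess–Martin periodinane, NaHCO3, CH2Cl2, 0 °C → rt
Reagents that add atoms: none
Why: Dess–Martin oxidation of the only secondary alcohol to the C-4 ketone under buffered, non-basic conditions, so that C-5 (now α to the ketone and β to the ester oxygen) is not epimerised and the aroyloxy group is not eliminated.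

Step 15
Reactants: 20 C-4 ketone
Product: 21 O-silylated target (4β-OH, 4α-isopropyl)
Conditions: iPrMgCl, CeCl3 (anhydrous), THF, −78 °C
Reagents that add atoms: isopropylmagnesium chloride, CC(C)[Mg]Cl
Why: Organocerium 1,2-addition: the weakly basic isopropylcerium reagent should add to the cyclopentanone faster than it enolises it or attacks the aryl ester, from the α-face (anti to the adjacent β-oriented C-5–C-6 bond and to the β C-1 methyl group), which sets C-4 as 4β-OH, 4α-isopropyl.

Step 16
Reactants: 21 O-silylated target (4β-OH, 4α-isopropyl)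
Product: 22 target, CNP0280165.4
Conditions: Bu4NF, AcOH, THF, 0 °C
Reagents that add atoms: none
Why: Fluoride cleavage of the aryl silyl ether, buffered with acetic acid so that the benzoate neither hydrolyses nor migrates, gives the free phenol of the target without touching any stereocentre.

**Compound list**

1 | 3-methylcyclopent-2-en-1-one | CC1=CC(=O)CC1 | starting material
2 | (R)-3-methylcyclopent-2-en-1-ol | O[C@H]1C=C(C)CC1 | intermediate
3 | cyclopentane-1,3-dione | O=C1CC(=O)CC1 | starting material
4 | chloro(diisopropyl)[(1R)-3-methylcyclopent-2-en-1-yloxy]silane (formed in the flask) | CC(C)[Si](Cl)(C(C)C)O[C@H]1C=C(C)CC1 | intermediate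
5 | 3-({diisopropyl[(1R)-3-methylcyclopent-2-en-1-yloxy]silyl}oxy)cyclopent-2-en-1-one | O=C1CCC(O[Si](C(C)C)(C(C)C)O[C@H]2C=C(C)CC2)=C1 | intermediate
6 | photoadduct: ring A / cyclobutane / ring C fused cis-anti-cis, C-9 ketone, O-4 and O-6 bridged by Si(iPr)2; bonds C-1–C-10 and C-5–C-6 on the α-face of ring A (cis to O-4), 1β-methyl, 5β-H, O-6 and H-10 on the convex face of ring C | O=C1CC[C@@]2(O[Si](C(C)C)(C(C)C)O[C@@H]3CC[C@]4(C)[C@@H]12)[C@H]34 | intermediate
7 | 8-methyl derivative of 6 (methyl on the convex face expected; centre enolised again in step 5) | O=C1[C@H](C)C[C@@]2(O[Si](C(C)C)(C(C)C)O[C@@H]3CC[C@]4(C)[C@@H]12)[C@H]34 | intermediate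
8 | 8-hydroxy-8-methyl derivative of 6 (hydroxyl on the convex face of ring C, methyl on the concave face) | O=C1[C@](C)(O)C[C@@]2(O[Si](C(C)C)(C(C)C)O[C@@H]3CC[C@]4(C)[C@@H]12)[C@H]34 | intermediate
9 | 8-O-triethylsilyl ether of 8 | O=C1[C@](C)(O[Si](CC)(CC)CC)C[C@@]2(O[Si](C(C)C)(C(C)C)O[C@@H]3CC[C@]4(C)[C@@H]12)[C@H]34 | intermediate
10 | C-9 alcohol from 9 (hydroxyl on the concave face, trans to H-10 and to the C-8 oxygen) | O[C@H]1[C@](C)(O[Si](CC)(CC)CC)C[C@@]2(O[Si](C(C)C)(C(C)C)O[C@@H]3CC[C@]4(C)[C@@H]12)[C@H]34 | intermediate
11 | C-9 methanesulfonate of 10 | CS(=O)(=O)O[C@H]1[C@](C)(O[Si](CC)(CC)CC)C[C@@]2(O[Si](C(C)C)(C(C)C)O[C@@H]3CC[C@]4(C)[C@@H]12)[C@H]34 | intermediate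
12 | cis-fused (5β-H) 4α-hydroxy-8α-(triethylsilyloxy)-1β,8β-dimethylbicyclo[5.3.0]dec-9-en-6-one, numbered as the target (formed in the flask) | O[C@@H]1CC[C@]2(C)C=C[C@](C)(O[Si](CC)(CC)CC)CC(=O)[C@@H]21 | intermediate
13 | trans-fused (5α-H) 4α-hydroxy-8α-(triethylsilyloxy)-1β,8β-dimethylbicyclo[5.3.0]dec-9-en-6-one, numbered as the target (formed in the flask) | O[C@@H]1CC[C@]2(C)C=C[C@](C)(O[Si](CC)(CC)CC)CC(=O)[C@H]21 | intermediate
14 | trans-fused (5α-H) 4α,8α-dihydroxy-1β,8β-dimethylbicyclo[5.3.0]dec-9-en-6-one, numbered as the target | O[C@@H]1CC[C@]2(C)C=C[C@](C)(O)CC(=O)[C@H]21 | intermediate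
15 | 4α-O-triethylsilyl ether of 14 | CC[Si](CC)(CC)O[C@@H]1CC[C@]2(C)C=C[C@](C)(O)CC(=O)[C@H]21 | intermediate
16 | 6α,8α-diol: 15 with the C-6 ketone reduced to the 6α-alcohol (6β-H) | CC[Si](CC)(CC)O[C@@H]1CC[C@]2(C)C=C[C@](C)(O)C[C@H](O)[C@H]21 | intermediate
17 | 4-[(tert-butyldimethylsilyl)oxy]benzoic acid | OC(=O)c1ccc(O[Si](C)(C)C(C)(C)C)cc1 | starting material
18 | 6α-[4-(tert-butyldimethylsilyloxy)benzoate] of 16 (4α-OSiEt3, 8α-OH) | CC[Si](CC)(CC)O[C@@H]1CC[C@]2(C)C=C[C@](C)(O)C[C@H](OC(=O)c3ccc(O[Si](C)(C)C(C)(C)C)cc3)[C@H]21 | intermediate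
19 | 4α-alcohol: 18 without the triethylsilyl group | O[C@@H]1CC[C@]2(C)C=C[C@](C)(O)C[C@H](OC(=O)c3ccc(O[Si](C)(C)C(C)(C)C)cc3)[C@H]21 | intermediate
20 | C-4 ketone: 19 oxidised at C-4 | O=C1CC[C@]2(C)C=C[C@](C)(O)C[C@H](OC(=O)c3ccc(O[Si](C)(C)C(C)(C)C)cc3)[C@H]21 | intermediate
21 | tert-butyldimethylsilyl ether (at the phenol) of the target: 4β-OH, 4α-isopropyl | CC(C)[C@]1(O)CC[C@]2(C)C=C[C@](C)(O)C[C@H](OC(=O)c3ccc(O[Si](C)(C)C(C)(C)C)cc3)[C@H]21 | intermediate
22 | CNP0280165.4 | CC(C)[C@]1(O)CC[C@]2(C)C=C[C@](C)(O)C[C@H](OC(=O)c3ccc(O)cc3)[C@H]21 | target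

**Step count and risks**

Total step count: 16. Longest linear sequence: 16 steps (from 1).

Steps most likely to fail:

1. Step 9. The tertiary triethylsilyl ether may be lost before the cyclobutane has opened, so that the freed C-8 alkoxide displaces the mesylate and the fragmentation is blocked. Later unmasking of O-8 under basic conditions may lead to retro-aldol opening of ring B, or the C-5 epimerisation may stop short. The fallback masks O-8 with a group that fluoride cannot remove and unmasks it oxidatively at the end; it sets out from 8. 4-Methoxybenzyl trichloroacetimidate with catalytic La(OTf)3 should give the 4-methoxybenzyl ether F1. NaBH4 reduction from the convex face gives the C-9 alcohol F2, and MsCl/Et3N gives the mesylate F3. Bu4NF then frees the C-6 alkoxide, which expels the mesylate in the Grob fragmentation, and K2CO3/MeOH epimerises C-5 to give the trans-fused 8-O-(4-methoxybenzyl) hydroxy ketone F4. DDQ in CH2Cl2/pH 7 buffer cleaves the benzyl ether, and the route is rejoined at 14.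

2. Step 15. The C-5 enolate may form and expel the C-6 aroyloxy group, or the reagent may attack the ester, instead of adding to the hindered ketone. The fallback introduces the ester last and sets out from 16. tBu2Si(OTf)2/2,6-lutidine ties the 6α,8α-diol into the cyclic silylene F5. PPTS/MeOH removes the triethylsilyl group to give the alcohol F6, and Dess–Martin oxidation gives the ketone F7, which has no acyloxy leaving group. iPrMgCl/CeCl3 adds from the α-face to give the tertiary alcohol F8, and HF·pyridine releases the triol F9. EDC/DMAP coupling of F9 with 17 acylates its only secondary hydroxyl, and the route is rejoined at 21.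

3. Step 11. The boron chelate may not form well in the seven-membered ring, so that hydride attacks from the α-face and the facial selectivity is poor or reversed. The fallback makes the opposite epimer on purpose and inverts it, and sets out from 15. Evans–Saksena reduction (Me4NBH(OAc)3, AcOH/MeCN, −20 °C) delivers hydride intramolecularly from the 8α-hydroxyl and should give the 6β-alcohol F10. A Mitsunobu reaction of F10 with 17 (PPh3, DIAD, toluene) forms the ester with inversion at C-6, and the route is rejoined at 18.

Further compounds
F1 | step 9 | 8-O-(4-methoxybenzyl) ether of 8 | O=C1[C@](C)(OCc5ccc(OC)cc5)C[C@@]2(O[Si](C(C)C)(C(C)C)O[C@@H]3CC[C@]4(C)[C@@H]12)[C@H]34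
F2 | step 9 | C-9 alcohol from F1 (hydroxyl on the concave face) | O[C@H]1[C@](C)(OCc5ccc(OC)cc5)C[C@@]2(O[Si](C(C)C)(C(C)C)O[C@@H]3CC[C@]4(C)[C@@H]12)[C@H]34
F3 | step 9 | C-9 methanesulfonate of F2 | CS(=O)(=O)O[C@H]1[C@](C)(OCc5ccc(OC)cc5)C[C@@]2(O[Si](C(C)C)(C(C)C)O[C@@H]3CC[C@]4(C)[C@@H]12)[C@H]34
F4 | step 9 | trans-fused (5α-H) 4α-hydroxy-8α-(4-methoxybenzyloxy)-1β,8β-dimethylbicyclo[5.3.0]dec-9-en-6-one, numbered as the target | O[C@@H]1CC[C@]2(C)C=C[C@](C)(OCc3ccc(OC)cc3)CC(=O)[C@H]21
F5 | step 15 | 6α,8α-O-(di-tert-butylsilylene) derivative of 16 | CC[Si](CC)(CC)O[C@@H]1CC[C@]2(C)C=C[C@@]3(C)C[C@H](O[Si](C(C)(C)C)(C(C)(C)C)O3)[C@H]21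
F6 | step 15 | 4α-alcohol from F5 | O[C@@H]1CC[C@]2(C)C=C[C@@]3(C)C[C@H](O[Si](C(C)(C)C)(C(C)(C)C)O3)[C@H]21
F7 | step 15 | C-4 ketone from F6 | O=C1CC[C@]2(C)C=C[C@@]3(C)C[C@H](O[Si](C(C)(C)C)(C(C)(C)C)O3)[C@H]21
F8 | step 15 | 4β-hydroxy-4α-isopropyl silylene from F7 | CC(C)[C@]1(O)CC[C@]2(C)C=C[C@@]3(C)C[C@H](O[Si](C(C)(C)C)(C(C)(C)C)O3)[C@H]21
F9 | step 15 | 4β,6α,8α-triol (target without the aroyl group) | CC(C)[C@]1(O)CC[C@]2(C)C=C[C@](C)(O)C[C@H](O)[C@H]21
F10 | step 11 | 6β-alcohol, the C-6 epimer of 16 | CC[Si](CC)(CC)O[C@@H]1CC[C@]2(C)C=C[C@](C)(O)C[C@@H](O)[C@H]21
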